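The route rests on cutting ring A (C1–C5, C10) and ring B (C5–C10) at C3–C4 and at C5–C10, the bond the two rings share. One intramolecular Diels–Alder reaction of an open-chain trienal, in which an (E)-2-methylenal (C4=C5) is linked by C6–C9 to a 2-silyloxydiene (C3=C2–C1=C10), closes both rings, makes C4 quaternary and sets C5–H cis to the C4 carbonyl. This cis relation in the target is the feature exploited, because the enal geometry encodes it, and the enol ether left at C2 is the masked C1=C10 enone. The precursor already carries C8, C9 and C13, taken from (R)-citronellol and an Ireland–Claisen rearrangement.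

Key step: step 15

Remark on the chemistry: atoms carry the locants C1–C15 of the target (ring A: C1, C2 (C=O), C3, C4, C5, C10; ring B: C5–C10; side chain C11–C15); the target is (4S,5S,8R,9S,13R).

Remark on the chemistry: the dienol ether is made as the triisopropylsilyl (TIPS) ether and C15–O is carried as the tert-butyldiphenylsilyl (TBDPS) ether, so that both withstand the strongly acidic cycloaddition catalyst.

Assumption: the facial sense of the oxazaborolidinium catalyst is taken from the usual model for 2-substituted enals (formyl C–H···O contact, s-trans enal, one face screened by a phenyl group), which points to the catalyst from (R)-α,α-diphenylprolinol; this sense was worked out from the model and not recalled from a known case, so if a first run shows the opposite sense, the enantiomeric catalyst is used with nothing else changed.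

Step 1
Reactants: 1 (R)-citronellol [(3R)-3,7-dimethyloct-6-en-1-ol]
Product: 2 tert-butyl{[(3R)-3,7-dimethyloct-6-en-1-yl]oxy}diphenylsilane
Conditions: TBDPSCl, imidazole, CH2Cl2, 0 °C to rt
Reagents that add atoms: tert-butyl(chloro)diphenylsilane, CC(C)(C)[Si](Cl)(c1ccccc1)c1ccccc1
Why: Silylation of a primary alcohol with a silyl chloride and imidazole is routine, and the TBDPS ether should outlast every base, hydride, oxidant and acid used before the last step.

Step 2
Reactants: 2 tert-butyl{[(3R)-3,7-dimethyloct-6-en-1-yl]oxy}diphenylsilane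
Product: 4 (4R)-6-[(tert-butyldiphenylsilyl)oxy]-4-methylhexanal, via ozonide 3 (not isolated)
Conditions: O3, CH2Cl2, −78 °C; then PPh3, −78 °C to rt
Reagents that add atoms: ozone, [O-][O+]=O
Why: Ozonolysis with reductive work-up cleaves the electron-rich trisubstituted alkene, and the C13 centre lies γ to the new aldehyde and cannot epimerise.

Step 3
Reactants: 4 (4R)-6-[(tert-butyldiphenylsilyl)oxy]-4-methylhexanal
Product: 5 tert-butyl{[(3R)-3-methylhept-6-yn-1-yl]oxy}diphenylsilane
Conditions: dimethyl (1-diazo-2-oxopropyl)phosphonate, K2CO3, MeOH, 0 °C to rt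
Reagents that add atoms: dimethyl (1-diazo-2-oxopropyl)phosphonate, COP(=O)(OC)C(=[N+]=[N-])C(C)=O
Why: The Seyferth–Gilbert homologation in its Ohira–Bestmann form turns an enolisable aldehyde into the terminal alkyne under mild carbonate conditions and adds the carbon that becomes C10.

Step 4
Reactants: 5 tert-butyl{[(3R)-3-methylhept-6-yn-1-yl]oxy}diphenylsilane; 6 acetaldehyde
Product: 8 (3E,7R)-9-[(tert-butyldiphenylsilyl)oxy]-4,7-dimethylnon-3-en-2-ol as both C2 epimers, via alkenylalane 7 (not isolated)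
Conditions: Me3Al, Cp2ZrCl2 (0.25 equiv), CH2Cl2, 0 °C to rt; excess Me3Al removed in vacuo; then CH3CHO, THF, −78 to 0 °C; aq. potassium sodium tartrate
Reagents that add atoms: trimethylaluminium, C[Al](C)C
Why: Zirconium-catalysed syn-carboalumination (Negishi) puts the new methyl on the internal alkyne carbon (C9) and aluminium on the terminus, and addition of the alkenylalane to the aldehyde with retention fixes the (E)-trisubstituted alkene, the carbinol epimers being of no consequence because the next step oxidises them.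

Step 5
Reactants: 8 (3E,7R)-9-[(tert-butyldiphenylsilyl)oxy]-4,7-dimethylnon-3-en-2-ol
Product: 9 (3E,7R)-9-[(tert-butyldiphenylsilyl)oxy]-4,7-dimethylnon-3-en-2-one
Conditions: MnO2 (excess), CH2Cl2, rt
Reagents that add atoms: none
Why: MnO2 oxidises allylic alcohols selectively and under neutral conditions, so the alkene geometry and the silyl ether are kept.

Step 6
Reactants: 9 (3E,7R)-9-[(tert-butyldiphenylsilyl)oxy]-4,7-dimethylnon-3-en-2-one
Product: 10 (2S,3E,7R)-9-[(tert-butyldiphenylsilyl)oxy]-4,7-dimethylnon-3-en-2-ol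
Conditions: (R)-2-methyl-CBS-oxazaborolidine (0.15 equiv), catecholborane, toluene, −78 °C
Reagents that add atoms: none
Why: In the Corey–Bakshi–Shibata reduction the ketone binds with the alkenyl group as the large and methyl as the small substituent, so the (R)-catalyst should deliver hydride to give the (S)-carbinol (the (S)-catalyst gives (R)-alcohols from aryl and alkenyl methyl ketones), and catecholborane at low temperature avoids 1,4-reduction.

Step 7
Reactants: 10 (2S,3E,7R)-9-[(tert-butyldiphenylsilyl)oxy]-4,7-dimethylnon-3-en-2-ol; 11 propanoic acid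
Product: 12 (2S,3E,7R)-9-[(tert-butyldiphenylsilyl)oxy]-4,7-dimethylnon-3-en-2-yl propanoate
Conditions: DCC, DMAP (cat.), CH2Cl2, 0 °C to rt
Reagents that add atoms: none
Why: Steglich esterification acylates the oxygen without breaking the C–O bond of the allylic carbinol, so its configuration and the alkene geometry are retained.

Step 8
Reactants: 12 (2S,3E,7R)-9-[(tert-butyldiphenylsilyl)oxy]-4,7-dimethylnon-3-en-2-yl propanoate
Product: 15 (2S,3R,4E)-2,3-dimethyl-3-{(3R)-5-[(tert-butyldiphenylsilyl)oxy]-3-methylpentyl}hex-4-en-1-ol, via silyl ketene acetal 13 (not isolated), via silyl ester 14 (not isolated)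
Conditions: LiN(i-Pr)2, THF/DMPU, −78 °C; TBSCl; −78 °C to rt, then 50 °C; then LiAlH4, 0 °C
Reagents that add atoms: none
Why: In this Ireland–Claisen rearrangement, enolisation in the presence of DMPU should give the (Z)-silyl ketene acetal (C8 methyl trans to the allylic oxygen), and the chair transition state with the carbinol methyl equatorial (an axial one would clash with the cis methyl on C9) relays the (S)-carbinol into C9 while the equatorial ketene acetal methyl sets C8 with its methyl cis to the C9 methyl as ring B requires, after which LiAlH4 reduces the silyl ester in the same flask.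

Step 9
Reactants: 15 (2S,3R,4E)-2,3-dimethyl-3-{(3R)-5-[(tert-butyldiphenylsilyl)oxy]-3-methylpentyl}hex-4-en-1-ol; 16 acetonitrile
Product: 18 (4R,5S,6E)-4,5-dimethyl-5-{(3R)-5-[(tert-butyldiphenylsilyl)oxy]-3-methylpentyl}oct-6-enenitrile, via triflate 17 (not isolated)
Conditions: Tf2O, 2,6-lutidine, CH2Cl2, −78 °C; then added to LiCH2CN (from CH3CN and n-BuLi, excess), THF, −78 to −20 °C
Reagents that add atoms: none
Why: SN2 displacement of a primary triflate by lithioacetonitrile adds C6 and C5 in one operation, the very reactive leaving group letting substitution at the β-branched C7 outrun elimination, and C8 is not touched.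

Step 10
Reactants: 18 (4R,5S,6E)-4,5-dimethyl-5-{(3R)-5-[(tert-butyldiphenylsilyl)oxy]-3-methylpentyl}oct-6-enenitrile
Product: 20 (4R,5S,8R)-10-[(tert-butyldiphenylsilyl)oxy]-5-formyl-4,5,8-trimethyldecanenitrile, via ozonide 19 (not isolated)
Conditions: O3, CH2Cl2, −78 °C; then PPh3, −78 °C to rt
Reagents that add atoms: ozone, [O-][O+]=O
Why: Ozonolysis cleaves the only alkene (nitrile and silyl ether are inert) to the C10 aldehyde, which sits on quaternary C9 and so cannot epimerise.

Step 11
Reactants: 20 (4R,5S,8R)-10-[(tert-butyldiphenylsilyl)oxy]-5-formyl-4,5,8-trimethyldecanenitrile; 21 dimethyl (2-oxopropyl)phosphonate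
Product: 22 (4R,5S,8R)-10-[(tert-butyldiphenylsilyl)oxy]-4,5,8-trimethyl-5-[(1E)-3-oxobut-1-en-1-yl]decanenitrile
Conditions: NaH, THF, 0 to 40 °C
Reagents that add atoms: none
Why: The Horner–Wadsworth–Emmons reaction of a stabilised ketophosphonate anion gives the (E)-enone (C10=C1), the aldehyde having no α-hydrogen and the anion being too weak a base to deprotonate the nitrile.

Step 12
Reactants: 22 (4R,5S,8R)-10-[(tert-butyldiphenylsilyl)oxy]-4,5,8-trimethyl-5-[(1E)-3-oxobut-1-en-1-yl]decanenitrile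
Product: 23 (4R,5S,8R)-10-[(tert-butyldiphenylsilyl)oxy]-4,5,8-trimethyl-5-{(1E)-3-[(triisopropylsilyl)oxy]buta-1,3-dien-1-yl}decanenitrile
Conditions: TIPSOTf, Et3N, CH2Cl2, −78 to 0 °C
Reagents that add atoms: triisopropylsilyl trifluoromethanesulfonate, CC(C)[Si](OS(=O)(=O)C(F)(F)F)(C(C)C)C(C)C
Why: Enol silylation of the methyl ketone with a silyl triflate and an amine base can only occur at C3, since the γ-position (C9) is quaternary, and gives the 2-silyloxydiene with the (E)-C10=C1 bond unchanged.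

Step 13
Reactants: 23 (4R,5S,8R)-10-[(tert-butyldiphenylsilyl)oxy]-4,5,8-trimethyl-5-{(1E)-3-[(triisopropylsilyl)oxy]buta-1,3-dien-1-yl}decanenitrile
Product: 25 (4R,5S,8R)-10-[(tert-butyldiphenylsilyl)oxy]-4,5,8-trimethyl-5-{(1E)-3-[(triisopropylsilyl)oxy]buta-1,3-dien-1-yl}decanal, via N-aluminoimine 24 (not isolated)
Conditions: i-Bu2AlH, toluene, −78 °C; then aq. potassium sodium tartrate, 0 °C
Reagents that add atoms: water, O
Why: Partial reduction of a nitrile with i-Bu2AlH stops at the N-aluminoimine, which hydrolyses to the C5 aldehyde under nearly neutral conditions that the TIPS dienol ether and the TBDPS ether tolerate.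

Step 14
Reactants: 25 (4R,5S,8R)-10-[(tert-butyldiphenylsilyl)oxy]-4,5,8-trimethyl-5-{(1E)-3-[(triisopropylsilyl)oxy]buta-1,3-dien-1-yl}decanal; 26 2-(triphenylphosphoranylidene)propanal
Product: 27 (2E,6R,7S,10R)-12-[(tert-butyldiphenylsilyl)oxy]-2,6,7,10-tetramethyl-7-{(1E)-3-[(triisopropylsilyl)oxy]buta-1,3-dien-1-yl}dodec-2-enal
Conditions: toluene, 60 °C
Reagents that add atoms: none
Why: Wittig olefination with the stabilised formyl ylide gives the (E)-2-methylenal under neutral conditions that spare the dienol ether, and the moderate temperature should keep the uncatalysed cycloaddition from starting.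

Step 15
Reactants: 27 (2E,6R,7S,10R)-12-[(tert-butyldiphenylsilyl)oxy]-2,6,7,10-tetramethyl-7-{(1E)-3-[(triisopropylsilyl)oxy]buta-1,3-dien-1-yl}dodec-2-enal
Product: 28 (1S,4aS,5S,6R,8aS)-5-{(3R)-5-[(tert-butyldiphenylsilyl)oxy]-3-methylpentyl}-1,5,6-trimethyl-3-[(triisopropylsilyl)oxy]-1,2,4a,5,6,7,8,8a-octahydronaphthalene-1-carbaldehyde
Conditions: (R)-B-(o-tolyl)oxazaborolidine from (R)-α,α-diphenylprolinol (0.2 equiv), Tf2NH (0.18 equiv), CH2Cl2, −78 to −40 °C; then Et3N
Reagents that add atoms: none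
Why: The protonated oxazaborolidine binds the formyl oxygen and lowers the enal LUMO, and a concerted but asynchronous intramolecular [4+2] cycloaddition follows in which C5–C10 forms ahead of C3–C4, the closest known reaction type being the type 1 intramolecular Diels–Alder reaction of 1,7,9-decatrienals under chiral oxazaborolidinium catalysis. Ring B (C5–C10) closes as the six-membered tether ring through a chair-like array of C6–C9, and ring A (C1–C5, C10) closes as the new cyclohexene, with the diene reacting s-cis and the enal s-trans. C4 and C5 are set together by suprafacial addition to the (E)-enal, which puts C5–H cis to the formyl group, and their absolute sense is set by the catalyst, which should leave the C4-Si/C5-Re face open; C10 follows from the endo (formyl) approach and gives the trans fusion shown, but step 16 removes this centre, so either fusion serves. The selectivity needed is facial selectivity relative to C8 and C9, where the substrate bias is small (the reacting chair carries the C8 methyl and the C11 chain axial), hence reagent control, while regiochemistry is no issue because the four-carbon tether allows only the C5–C10/C3–C4 pairing. The quaternary C9 favours the coiled conformer, the TIPS enol ether should withstand the acidic catalyst, and the low temperature suppresses the unselective uncatalysed reaction.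

Step 16
Reactants: 28 (1S,4aS,5S,6R,8aS)-5-{(3R)-5-[(tert-butyldiphenylsilyl)oxy]-3-methylpentyl}-1,5,6-trimethyl-3-[(triisopropylsilyl)oxy]-1,2,4a,5,6,7,8,8a-octahydronaphthalene-1-carbaldehyde
Product: 29 (1S,5S,6R,8aS)-5-{(3R)-5-[(tert-butyldiphenylsilyl)oxy]-3-methylpentyl}-1,5,6-trimethyl-3-oxo-1,2,3,5,6,7,8,8a-octahydronaphthalene-1-carbaldehyde
Conditions: Pd(OAc)2 (1.2 equiv), MeCN/DMSO, rt to 40 °C
Reagents that add atoms: none
Why: In the Saegusa–Ito oxidation palladation of the enol ether at C1 is followed by β-hydride elimination of C10–H, the only β-hydrogen, which gives the C1=C10 enone and removes the C10 stereocentre.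

Step 17
Reactants: 29 (1S,5S,6R,8aS)-5-{(3R)-5-[(tert-butyldiphenylsilyl)oxy]-3-methylpentyl}-1,5,6-trimethyl-3-oxo-1,2,3,5,6,7,8,8a-octahydronaphthalene-1-carbaldehyde
Product: 30 (1S,5S,6R,8aS)-5-{(3R)-5-[(tert-butyldiphenylsilyl)oxy]-3-methylpentyl}-1,5,6-trimethyl-3-oxo-1,2,3,5,6,7,8,8a-octahydronaphthalene-1-carboxylic acid
Conditions: NaClO2, NaH2PO4, 2-methylbut-2-ene, t-BuOH/H2O, 0 °C to rt
Reagents that add atoms: sodium chlorite, [Na+].[O-]Cl=O
Why: The Pinnick oxidation converts even hindered, non-enolisable aldehydes to acids, and the alkene scavenger removes hypochlorous acid so that the enone is spared.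

Step 18
Reactants: 30 (1S,5S,6R,8aS)-5-{(3R)-5-[(tert-butyldiphenylsilyl)oxy]-3-methylpentyl}-1,5,6-trimethyl-3-oxo-1,2,3,5,6,7,8,8a-octahydronaphthalene-1-carboxylic acid
Product: 31 methyl (1S,5S,6R,8aS)-5-{(3R)-5-[(tert-butyldiphenylsilyl)oxy]-3-methylpentyl}-1,5,6-trimethyl-3-oxo-1,2,3,5,6,7,8,8a-octahydronaphthalene-1-carboxylate
Conditions: TMSCHN2, toluene/MeOH, 0 °C
Reagents that add atoms: (trimethylsilyl)diazomethane, C[Si](C)(C)C=[N+]=[N-]
Why: O-Methylation of the carboxylic acid by the diazoalkane proceeds through proton transfer and alkylation at oxygen, so the crowding at quaternary C4 does not matter.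

Step 19
Reactants: 31 methyl (1S,5S,6R,8aS)-5-{(3R)-5-[(tert-butyldiphenylsilyl)oxy]-3-methylpentyl}-1,5,6-trimethyl-3-oxo-1,2,3,5,6,7,8,8a-octahydronaphthalene-1-carboxylate
Product: 32 methyl (1S,5S,6R,8aS)-5-[(3R)-5-hydroxy-3-methylpentyl]-1,5,6-trimethyl-3-oxo-1,2,3,5,6,7,8,8a-octahydronaphthalene-1-carboxylate (CNP0157174.1)
Conditions: HF·pyridine, pyridine, THF, 0 °C to rt
Reagents that add atoms: none
Why: Fluoride-driven cleavage of the primary silyl ether under buffered conditions frees the C15 alcohol without affecting the methyl ester, the enone or any stereocentre.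

Compound list
1 | (R)-citronellol, (3R)-3,7-dimethyloct-6-en-1-ol | C[C@H](CCC=C(C)C)CCO | starting material
2 | tert-butyl{[(3R)-3,7-dimethyloct-6-en-1-yl]oxy}diphenylsilane | C[C@H](CCC=C(C)C)CCO[Si](c1ccccc1)(c1ccccc1)C(C)(C)C | intermediate
3 | ozonide of 2, 3-{(3R)-5-[(tert-butyldiphenylsilyl)oxy]-3-methylpentyl}-5,5-dimethyl-1,2,4-trioxolane (ring carbon unassigned) | C[C@H](CCC1OOC(C)(C)O1)CCO[Si](c1ccccc1)(c1ccccc1)C(C)(C)C | intermediate (not isolated)
4 | (4R)-6-[(tert-butyldiphenylsilyl)oxy]-4-methylhexanal | C[C@H](CCC=O)CCO[Si](c1ccccc1)(c1ccccc1)C(C)(C)C | intermediate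
5 | tert-butyl{[(3R)-3-methylhept-6-yn-1-yl]oxy}diphenylsilane | C[C@H](CCC#C)CCO[Si](c1ccccc1)(c1ccccc1)C(C)(C)C | intermediate
6 | acetaldehyde | CC=O | starting material
7 | {(1E,5R)-7-[(tert-butyldiphenylsilyl)oxy]-2,5-dimethylhept-1-en-1-yl}dimethylalumane | C[Al](C)/C=C(\C)CC[C@@H](C)CCO[Si](c1ccccc1)(c1ccccc1)C(C)(C)C | intermediate (not isolated)
8 | (3E,7R)-9-[(tert-butyldiphenylsilyl)oxy]-4,7-dimethylnon-3-en-2-ol, both C2 epimers | CC(O)/C=C(\C)CC[C@@H](C)CCO[Si](c1ccccc1)(c1ccccc1)C(C)(C)C | intermediate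
9 | (3E,7R)-9-[(tert-butyldiphenylsilyl)oxy]-4,7-dimethylnon-3-en-2-one | CC(=O)/C=C(\C)CC[C@@H](C)CCO[Si](c1ccccc1)(c1ccccc1)C(C)(C)C | intermediate
10 | (2S,3E,7R)-9-[(tert-butyldiphenylsilyl)oxy]-4,7-dimethylnon-3-en-2-ol | C[C@H](O)/C=C(\C)CC[C@@H](C)CCO[Si](c1ccccc1)(c1ccccc1)C(C)(C)C | intermediate
11 | propanoic acid | CCC(=O)O | starting material
12 | (2S,3E,7R)-9-[(tert-butyldiphenylsilyl)oxy]-4,7-dimethylnon-3-en-2-yl propanoate | CCC(=O)O[C@@H](C)/C=C(\C)CC[C@@H](C)CCO[Si](c1ccccc1)(c1ccccc1)C(C)(C)C | intermediate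
13 | (Z)-O-(tert-butyldimethylsilyl) ketene acetal of 12 (methyl cis to OSi) | C/C=C(\O[Si](C)(C)C(C)(C)C)O[C@@H](C)/C=C(\C)CC[C@@H](C)CCO[Si](c1ccccc1)(c1ccccc1)C(C)(C)C | intermediate (not isolated)
14 | tert-butyldimethylsilyl (2S,3R,4E)-2,3-dimethyl-3-{(3R)-5-[(tert-butyldiphenylsilyl)oxy]-3-methylpentyl}hex-4-enoate | CC(C)(C)[Si](C)(C)OC(=O)[C@@H](C)[C@](C)(CC[C@@H](C)CCO[Si](c1ccccc1)(c1ccccc1)C(C)(C)C)/C=C/C | intermediate (not isolated)
15 | (2S,3R,4E)-2,3-dimethyl-3-{(3R)-5-[(tert-butyldiphenylsilyl)oxy]-3-methylpentyl}hex-4-en-1-ol | OC[C@@H](C)[C@](C)(CC[C@@H](C)CCO[Si](c1ccccc1)(c1ccccc1)C(C)(C)C)/C=C/C | intermediate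
16 | acetonitrile | CC#N | starting material
17 | (2S,3R,4E)-2,3-dimethyl-3-{(3R)-5-[(tert-butyldiphenylsilyl)oxy]-3-methylpentyl}hex-4-en-1-yl trifluoromethanesulfonate | FC(F)(F)S(=O)(=O)OC[C@@H](C)[C@](C)(CC[C@@H](C)CCO[Si](c1ccccc1)(c1ccccc1)C(C)(C)C)/C=C/C | intermediate (not isolated)
18 | (4R,5S,6E)-4,5-dimethyl-5-{(3R)-5-[(tert-butyldiphenylsilyl)oxy]-3-methylpentyl}oct-6-enenitrile | N#CCC[C@@H](C)[C@](C)(CC[C@@H](C)CCO[Si](c1ccccc1)(c1ccccc1)C(C)(C)C)/C=C/C | intermediate
19 | ozonide of 18 (1,2,4-trioxolane across the former C10=C alkene, ring carbons unassigned) | N#CCC[C@@H](C)[C@](C)(CC[C@@H](C)CCO[Si](c1ccccc1)(c1ccccc1)C(C)(C)C)C1OOC(C)O1 | intermediate (not isolated)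
20 | (4R,5S,8R)-10-[(tert-butyldiphenylsilyl)oxy]-5-formyl-4,5,8-trimethyldecanenitrile | N#CCC[C@@H](C)[C@](C)(CC[C@@H](C)CCO[Si](c1ccccc1)(c1ccccc1)C(C)(C)C)C=O | intermediate
21 | dimethyl (2-oxopropyl)phosphonate | COP(=O)(CC(C)=O)OC | starting material
22 | (4R,5S,8R)-10-[(tert-butyldiphenylsilyl)oxy]-4,5,8-trimethyl-5-[(1E)-3-oxobut-1-en-1-yl]decanenitrile | N#CCC[C@@H](C)[C@](C)(CC[C@@H](C)CCO[Si](c1ccccc1)(c1ccccc1)C(C)(C)C)/C=C/C(C)=O | intermediate
23 | (4R,5S,8R)-10-[(tert-butyldiphenylsilyl)oxy]-4,5,8-trimethyl-5-{(1E)-3-[(triisopropylsilyl)oxy]buta-1,3-dien-1-yl}decanenitrile | N#CCC[C@@H](C)[C@](C)(CC[C@@H](C)CCO[Si](c1ccccc1)(c1ccccc1)C(C)(C)C)/C=C/C(=C)O[Si](C(C)C)(C(C)C)C(C)C | intermediate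
24 | N-(diisobutylalumino)aldimine from 23 | CC(C)C[Al](CC(C)C)N=CCC[C@@H](C)[C@](C)(CC[C@@H](C)CCO[Si](c1ccccc1)(c1ccccc1)C(C)(C)C)/C=C/C(=C)O[Si](C(C)C)(C(C)C)C(C)C | intermediate (not isolated)
25 | (4R,5S,8R)-10-[(tert-butyldiphenylsilyl)oxy]-4,5,8-trimethyl-5-{(1E)-3-[(triisopropylsilyl)oxy]buta-1,3-dien-1-yl}decanal | O=CCC[C@@H](C)[C@](C)(CC[C@@H](C)CCO[Si](c1ccccc1)(c1ccccc1)C(C)(C)C)/C=C/C(=C)O[Si](C(C)C)(C(C)C)C(C)C | intermediate
26 | 2-(triphenylphosphoranylidene)propanal | CC(C=O)=P(c1ccccc1)(c1ccccc1)c1ccccc1 | starting material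
27 | (2E,6R,7S,10R)-12-[(tert-butyldiphenylsilyl)oxy]-2,6,7,10-tetramethyl-7-{(1E)-3-[(triisopropylsilyl)oxy]buta-1,3-dien-1-yl}dodec-2-enal (cycloaddition precursor) | O=C/C(C)=C/CC[C@@H](C)[C@](C)(CC[C@@H](C)CCO[Si](c1ccccc1)(c1ccccc1)C(C)(C)C)/C=C/C(=C)O[Si](C(C)C)(C(C)C)C(C)C | intermediate
28 | (1S,4aS,5S,6R,8aS)-5-{(3R)-5-[(tert-butyldiphenylsilyl)oxy]-3-methylpentyl}-1,5,6-trimethyl-3-[(triisopropylsilyl)oxy]-1,2,4a,5,6,7,8,8a-octahydronaphthalene-1-carbaldehyde (trans-fused; 4S,5S,8R,9S,10S,13R in C1–C15 locants) | O=C[C@@]1(C)CC(O[Si](C(C)C)(C(C)C)C(C)C)=C[C@@H]2[C@@H]1CC[C@@H](C)[C@]2(C)CC[C@@H](C)CCO[Si](c1ccccc1)(c1ccccc1)C(C)(C)C | intermediate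
29 | (1S,5S,6R,8aS)-5-{(3R)-5-[(tert-butyldiphenylsilyl)oxy]-3-methylpentyl}-1,5,6-trimethyl-3-oxo-1,2,3,5,6,7,8,8a-octahydronaphthalene-1-carbaldehyde | O=C[C@@]1(C)CC(=O)C=C2[C@@H]1CC[C@@H](C)[C@]2(C)CC[C@@H](C)CCO[Si](c1ccccc1)(c1ccccc1)C(C)(C)C | intermediate
30 | (1S,5S,6R,8aS)-5-{(3R)-5-[(tert-butyldiphenylsilyl)oxy]-3-methylpentyl}-1,5,6-trimethyl-3-oxo-1,2,3,5,6,7,8,8a-octahydronaphthalene-1-carboxylic acid | OC(=O)[C@@]1(C)CC(=O)C=C2[C@@H]1CC[C@@H](C)[C@]2(C)CC[C@@H](C)CCO[Si](c1ccccc1)(c1ccccc1)C(C)(C)C | intermediate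
31 | methyl (1S,5S,6R,8aS)-5-{(3R)-5-[(tert-butyldiphenylsilyl)oxy]-3-methylpentyl}-1,5,6-trimethyl-3-oxo-1,2,3,5,6,7,8,8a-octahydronaphthalene-1-carboxylate | COC(=O)[C@@]1(C)CC(=O)C=C2[C@@H]1CC[C@@H](C)[C@]2(C)CC[C@@H](C)CCO[Si](c1ccccc1)(c1ccccc1)C(C)(C)C | intermediate
32 | methyl (1S,5S,6R,8aS)-5-[(3R)-5-hydroxy-3-methylpentyl]-1,5,6-trimethyl-3-oxo-1,2,3,5,6,7,8,8a-octahydronaphthalene-1-carboxylate (CNP0157174.1) | COC(=O)[C@@]1(C)CC(=O)C=C2[C@@H]1CC[C@@H](C)[C@]2(C)CC[C@@H](C)CCO | target

Total step count: 19. Longest linear sequence: 19 steps (from 1 to 32; 14 steps to the cycloaddition precursor, the key step, 4 steps after it).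

Steps most likely to fail

Step 15. The cycloaddition may be slow, because the tether forces the nucleophilic diene terminus C3 onto the α-carbon C4 instead of the electrophilic C5. During a slow run the acidic catalyst may strip the silyl group from the dienol ether, or it may fail to override the conformational preference of the C8/C9 tether, so that facial control erodes. The fallback replaces Lewis-acid catalysis at the aldehyde oxidation level by a neutral thermal cycloaddition at the ester oxidation level. It sets out from aldehyde 25. Wittig olefination with methyl 2-(triphenylphosphoranylidene)propanoate (toluene, 80 °C) should give the methyl (2E)-trienoate F1. Heating in toluene at 170–180 °C (sealed vessel, BHT, base-washed glass) should give the bicyclic methyl ester enol ether F2 as ring-fusion epimers, which converge in the next operation. Saegusa–Ito oxidation as in step 16 then gives methyl ester 31, where the route is rejoined and steps 17 and 18 fall away. Facial selectivity then rests on the substrate alone, so the two C4/C5 diastereomers, the only isomers left at 31, would be separated by chromatography there.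

Step 16. Palladation of the bulky TIPS enol ether may be sluggish and the β-hydrogen at C10, next to quaternary C9, hard to reach, so that protodesilylation to the saturated C2 ketone and deposition of palladium metal overtake the dehydrogenation. The fallback replaces the palladium-mediated dehydrogenation by halogenation and base-induced elimination. It sets out from enol ether 28. N-Bromosuccinimide (THF, 0 °C) should brominate C1 with loss of the silyl group to give the C1 α-bromo ketone F3. Li2CO3 and LiBr in DMF at 110 °C should then eliminate HBr across C1–C10, the only direction open because C4 is quaternary, and return the route at enone aldehyde 29.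

Step 8. Incomplete control of the ketene acetal geometry passes directly into the C8 epimer, and the doubly substituted alkene terminus may slow the rearrangement enough for C-silylation or elimination of the allylic ester to compete. The fallback fixes the enol ether geometry by catalytic alkene isomerisation instead of by enolisation. It sets out from alcohol 10. NaH and allyl bromide (THF/DMF) should give the allyl ether F4. The cationic complex [Ir(PCy3)3]BPh4, formed from [IrCl(C8H14)2]2, PCy3 and NaBPh4 in CH2Cl2/acetone at rt, should isomerise only the unsubstituted allyl group to the (E)-1-propenyl ether F5, which is not isolated. After addition of PPh3, warming to 60 °C should bring about the aliphatic Claisen rearrangement through the same chair as in step 8 (propenyl methyl and carbinol methyl equatorial) to give the aldehyde F6. This aldehyde is reduced at once with NaBH4 in MeOH at 0 °C, before C8 can epimerise, which returns the route at alcohol 15.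

Further compounds
F1 | step 15 | methyl (2E,6R,7S,10R)-12-[(tert-butyldiphenylsilyl)oxy]-2,6,7,10-tetramethyl-7-{(1E)-3-[(triisopropylsilyl)oxy]buta-1,3-dien-1-yl}dodec-2-enoate | COC(=O)/C(C)=C/CC[C@@H](C)[C@](C)(CC[C@@H](C)CCO[Si](c1ccccc1)(c1ccccc1)C(C)(C)C)/C=C/C(=C)O[Si](C(C)C)(C(C)C)C(C)C
F2 | step 15 | methyl (1S,5S,6R,8aS)-5-{(3R)-5-[(tert-butyldiphenylsilyl)oxy]-3-methylpentyl}-1,5,6-trimethyl-3-[(triisopropylsilyl)oxy]-1,2,4a,5,6,7,8,8a-octahydronaphthalene-1-carboxylate, both C4a epimers | COC(=O)[C@@]1(C)CC(O[Si](C(C)C)(C(C)C)C(C)C)=CC2[C@@H]1CC[C@@H](C)[C@]2(C)CC[C@@H](C)CCO[Si](c1ccccc1)(c1ccccc1)C(C)(C)C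
F3 | step 16 | (1S,4aR,5S,6R,8aS)-4-bromo-5-{(3R)-5-[(tert-butyldiphenylsilyl)oxy]-3-methylpentyl}-1,5,6-trimethyl-3-oxodecahydronaphthalene-1-carbaldehyde, bromide configuration unassigned | O=C[C@@]1(C)CC(=O)C(Br)[C@@H]2[C@@H]1CC[C@@H](C)[C@]2(C)CC[C@@H](C)CCO[Si](c1ccccc1)(c1ccccc1)C(C)(C)C
F4 | step 8 | tert-butyl{[(3R,6E,8S)-3,6-dimethyl-8-(prop-2-en-1-yloxy)non-6-en-1-yl]oxy}diphenylsilane | C=CCO[C@@H](C)/C=C(\C)CC[C@@H](C)CCO[Si](c1ccccc1)(c1ccccc1)C(C)(C)C
F5 | step 8 | tert-butyl{[(3R,6E,8S)-3,6-dimethyl-8-{[(1E)-prop-1-en-1-yl]oxy}non-6-en-1-yl]oxy}diphenylsilane | C/C=C/O[C@@H](C)/C=C(\C)CC[C@@H](C)CCO[Si](c1ccccc1)(c1ccccc1)C(C)(C)C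
F6 | step 8 | (2S,3R,4E)-2,3-dimethyl-3-{(3R)-5-[(tert-butyldiphenylsilyl)oxy]-3-methylpentyl}hex-4-enal | O=C[C@@H](C)[C@](C)(CC[C@@H](C)CCO[Si](c1ccccc1)(c1ccccc1)C(C)(C)C)/C=C/C
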